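You read gamma and eta at 5.0 min, so count half-lives first. Birch, with the same nucleophile charges, had its starting material down to 33% at 10.0 s. That reads as a half-life of 6.25 s, so 5.0 min at 20 °C holds 48.0 half-lives. So the reading in gamma comes after many half-lives of the starting material, and the question is how it was split.

| flask | starting material | first nucleophile | second nucleophile | protic impurity | temperature | remark | time |
|---|---|---|---|---|---|---|---|
| birch | 0.10 M | 0.095 M | 0.30 M | 0.060 M | 20 °C | run made earlier |  |
| gamma | 0.10 M | 0.0950 M | 0.300 M | 0.0300 M | 20 °C |  | 5.0 min |
| eta | 0.10 M | 0.0950 M | 0.300 M | 0.0300 M | 45 °C |  | 5.0 min |

birch run (percent of the starting material charged)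

| time / s | target / % | starting material / % | intermediate / % | other capture product / % |
|---|---|---|---|---|
| 10.0 | 2 | 33 | 0 | 65 |
| 15.0 | 3 | 18 | 0 | 78 |
| 25.0 | 2 | 8 | 2 | 91 |
| 50.0 | 4 | 0 | 2 | 94 |
| 90.0 | 2 | 3 | 0 | 97 |

(each reading ± 1.5 percentage points)

- which of these there is most of at the end, counted by the starting material in it, gamma (intermediate / target / starting material / other capture product)
- which of these there is most of at the end, counted by the starting material in it, eta (intermediate / target / starting material / other capture product)
- amount of the one of these that there is most of at the end, in percent of the starting material charged, gamma
- amount of the one of these that there is most of at the end, in percent of the starting material charged, eta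

- what was read earlier has a scatter of 1.5 percentage points, one standard deviation
- the earlier runs do not show what temperature does; that part of a forecast is a guess
- no earlier run changes the charge of protic impurity; that part of a forecast is a guess

Run it slowly. In the first instants the starting material turns into intermediate. Birch reads 2% of intermediate at 25.0 s, against 91% of other capture product, so it does not pile up.

In the middle, each intermediate is taken by one nucleophile or the other. What matters here is the offer g, the charge of second nucleophile divided by the charge of first nucleophile. It is 3.16 in gamma and in eta alike. Birch's last 3 target readings average 2.67%, against 97% of other capture product at the last reading. That gives a capture ratio of 36.4, a rough figure, since the scatter is 1.5 percentage points.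

At the end, birch reads 0% of starting material at 50.0 s. No run shows what the protic impurity or the temperature does. My own reckoning keeps birch's ratio and gives 97.3% of other capture product in both flasks, and that part is a guess.

The forecast also names other capture product in both flasks, but lower: 92% in gamma and 89% in eta. Its grounds for gamma: “If capture is first order in impurity, halving it gives a ratio near 15:1”.

The flasks give 95.7% in gamma and 94.4% in eta.

    first nucleophile + protic impurity → quenched reagent (k = 2.58 /M/s, Ea = 57.0 kJ/mol)
    starting material → intermediate (k = 0.111 /s, Ea = 68.0 kJ/mol)
    first nucleophile + intermediate → target (k = 513 /M/s, Ea = 39.0 kJ/mol)
    second nucleophile + intermediate → other capture product (k = 3310 /M/s, Ea = 31.0 kJ/mol)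
    (constants at 20 °C)

Moved by a factor of 1.3, the settings of gamma rank second nucleophile (1.5 points), then first nucleophile (1.4 points), then protic impurity (0.32 points), then starting material (0.22 points), then time (under 0.05 points). Eta's capture ratio is 16.9 at an offer of 3.16. The neighbour of eta with 0.24 M of first nucleophile has an offer of 1.25. Scaling by the offer gives that neighbour a ratio of 6.67, or 13.0% of target, and it holds 14.1%.

All runs were computed with made-up constants, and the scatter is random.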